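**Plan**

Numbering: ring C1 (C=O), C2=C3, C4 (CHOH), C5 (quaternary C–OH); side chain C6 (CHOAc) to C20.
Retrosynthesis: C2=C3 goes back to a saturated ketone and the cis C4/C5 diol to a C4=C5 alkene. The 2-substituted cyclopent-2-enone so revealed is cut at C3–C4, C1–C2 and C1–C5 into a terminal propargylic acetate (C4, C5, C6–C20), ethene (C2, C3) and CO (C1). The alkyne is cut at C5–C6 into an acetylide and pentadecanal.
Forward: the C17 chain is joined first, the single ring is then closed by a cobalt-mediated (2+2+1) cycloaddition, and the ring is oxidised last (cis-dihydroxylation, acetonide, C2–C3 dehydrogenation, deprotection).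
Stereochemistry: C6 (S) comes from Noyori transfer hydrogenation of the ynone; C4 (S) and C5 (R) come together from one osmium cis-dihydroxylation on the alkene face anti to the C6 acetoxy group.

Key step: step 6

Remark: the target SMILES is read as the (4S,5R,6S) isomer, with the C4 and C5 hydroxyls cis to each other and trans to the side chain on C5; the CO unit (C1) is taken from the carbonyl ligands of Co2(CO)8, so no CO atmosphere is assumed.

**Route**

Step 1
Reactants: 1 ethynyltrimethylsilane; 2 pentadecanal
Product: 4 rac-1-(trimethylsilyl)heptadec-1-yn-3-ol, via lithium (trimethylsilyl)acetylide 3 (not isolated)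
Conditions: n-BuLi, THF, −78 °C; then 2, −78 → 0 °C; H2O
Reagents that add atoms: none
Why: Deprotonation of the terminal alkyne and 1,2-addition of the lithium acetylide to the unhindered aliphatic aldehyde (acetylide addition to a carbonyl) should join C5 to C6 and give the propargylic alcohol as a racemate, the stereocentre being set in step 3.

Step 2
Reactants: 4 rac-1-(trimethylsilyl)heptadec-1-yn-3-ol
Product: 5 1-(trimethylsilyl)heptadec-1-yn-3-one
Conditions: Dess–Martin periodinane, CH2Cl2, 0 °C → rt
Reagents that add atoms: none
Why: Dess–Martin oxidation of the secondary propargylic alcohol should give the ynone under neutral conditions that leave the alkynyl C–Si bond intact.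

Step 3
Reactants: 5 1-(trimethylsilyl)heptadec-1-yn-3-one
Product: 6 (3S)-1-(trimethylsilyl)heptadec-1-yn-3-ol
Conditions: RuCl(p-cymene)[(S,S)-TsDPEN] (2 mol%), i-PrOH, rt
Reagents that add atoms: none
Why: Noyori asymmetric transfer hydrogenation of an alkynyl ketone, in which the hydride RuH(p-cymene)[(S,S)-TsDPEN] places the alkynyl group where the aryl group of an aryl ketone sits and should therefore deliver hydrogen to the face that gives the (S)-carbinol (C6) with high enantioselectivity, without reducing the alkyne.

Step 4
Reactants: 6 (3S)-1-(trimethylsilyl)heptadec-1-yn-3-ol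
Product: 7 (3S)-heptadec-1-yn-3-ol
Conditions: K2CO3 (cat.), MeOH, rt
Reagents that add atoms: none
Why: Base-catalysed protodesilylation (methanolysis of the alkynyl C–Si bond) should free the terminal alkyne without touching the carbinol centre.

Step 5
Reactants: 7 (3S)-heptadec-1-yn-3-ol
Product: 8 (3S)-heptadec-1-yn-3-yl acetate
Conditions: Ac2O, pyridine, DMAP (cat.), CH2Cl2, 0 °C → rt
Reagents that add atoms: acetic anhydride, CC(=O)OC(C)=O
Why: DMAP-catalysed acylation of the secondary alcohol installs the acetate of the target with retention at C6, since the C6–O bond is not broken.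

Step 6
Reactants: 8 (3S)-heptadec-1-yn-3-yl acetate; 9 ethene
Product: 11 2-[(1S)-1-acetoxypentadecyl]cyclopent-2-en-1-one, via Co2(CO)6–alkyne complex 10 (not isolated)
Conditions: Co2(CO)8 (1.1 equiv), CH2Cl2, rt; then 9 (6 bar), NMO (6 equiv), 4 Å MS, CH2Cl2, rt
Reagents that add atoms: dicobalt octacarbonyl Co2(CO)8 (source of the C1 carbonyl), O=C=[Co](=C=O)(=C=O)(=C=O)[Co](=C=O)(=C=O)(=C=O)=C=O
Why: Pauson–Khand (2+2+1) cycloaddition: NMO oxidises one CO ligand of complex 10 to CO2 and so opens a site on cobalt, ethene binds there and inserts into the Co–C bond of the unsubstituted alkyne carbon C4 (forming C3–C4), a CO ligand then inserts at C2 (C1–C2), and reductive elimination joins C1 to C5 and releases the enone. The closest known reaction type is the amine N-oxide-promoted intermolecular Pauson–Khand reaction of terminal alkyne–Co2(CO)6 complexes with ethene under a few bar of pressure. The five-membered ring C1–C5 is closed inside the cobaltacycle by migratory insertion and reductive elimination, that is as a metal-templated cycloaddition and not as a polar cyclisation. No stereocentre is created, and C6 should pass through unchanged because the neutral, Lewis-acid-free medium generates no cobalt-stabilised propargylic cation. The step needs the side chain on C5 next to the carbonyl, which the terminal alkyne secures because the alkene couples to the sterically free alkyne carbon, while symmetric ethene raises no regiochemical question of its own. All twenty skeletal carbons are in place after this step, and the acetate rides along as a spectator.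

Step 7
Reactants: 11 2-[(1S)-1-acetoxypentadecyl]cyclopent-2-en-1-one
Product: 12 (2R,3S)-2-[(1S)-1-acetoxypentadecyl]-2,3-dihydroxycyclopentan-1-one
Conditions: K2OsO2(OH)4 (2 mol%), NMO (1.3 equiv), citric acid (1 equiv), t-BuOH/H2O 1:1, rt
Reagents that add atoms: N-methylmorpholine N-oxide, C[N+]1([O-])CCOCC1; water, O (both oxygens are passed on through the osmium catalyst)
Why: Osmium-catalysed cis-dihydroxylation in citric-acid-buffered medium (suited to electron-poor alkenes and mild enough to keep the acetate in place) adds O4 and O5 to one face of C4=C5 through a cyclic osmate ester, so the diol is cis by mechanism, and in the conformer with C6–H eclipsing C4=C5 osmium should add anti to the allylic acetoxy group, which corresponds to the 4S,5R configuration of the target.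

Step 8
Reactants: 12 (2R,3S)-2-[(1S)-1-acetoxypentadecyl]-2,3-dihydroxycyclopentan-1-one
Product: 13 (1S)-1-[(3aR,6aS)-2,2-dimethyl-4-oxotetrahydro-3aH-cyclopenta[d][1,3]dioxol-3a-yl]pentadecyl acetate (C4/C5 acetonide of 12)
Conditions: 2,2-dimethoxypropane, PPTS (cat.), acetone, rt
Reagents that add atoms: 2,2-dimethoxypropane, COC(C)(C)OC
Why: Acid-catalysed transacetalisation (acetonide formation) should close a cis-fused dioxolane on the cis C4/C5 diol and so shield both hydroxyls from silylation, oxidation and acetyl migration in the next two steps.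

Step 9
Reactants: 13 acetonide ketone
Product: 14 (1S)-1-[(3aR,6aS)-2,2-dimethyl-4-(trimethylsilyloxy)-6,6a-dihydro-3aH-cyclopenta[d][1,3]dioxol-3a-yl]pentadecyl acetate (C1=C2 trimethylsilyl enol ether of 13)
Conditions: TMSOTf, Et3N, CH2Cl2, −20 → 0 °C
Reagents that add atoms: trimethylsilyl trifluoromethanesulfonate, C[Si](C)(C)OS(=O)(=O)C(F)(F)F
Why: Silyl enol ether formation by soft enolisation can only take place toward C2 because C5 is quaternary, and it avoids a metal enolate that could attack the C6 acetate.

Step 10
Reactants: 14 trimethylsilyl enol ether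
Product: 15 (1S)-1-[(3aS,6aS)-2,2-dimethyl-4-oxo-4,6a-dihydro-3aH-cyclopenta[d][1,3]dioxol-3a-yl]pentadecyl acetate (C2=C3 enone; the spatial arrangement is unchanged and only the ranking at C5 differs)
Conditions: Pd(OAc)2 (1.1 equiv), MeCN, rt
Reagents that add atoms: none
Why: Saegusa–Ito oxidation, in which the silyl enol ether is converted into a C2-bound enolate of divalent palladium and β-hydride elimination of a C3 hydrogen installs C2=C3 regiospecifically, with C4 and C5 untouched.

Step 11
Reactants: 15 enone acetonide
Product: 16 (4S,5R)-5-[(1S)-1-acetoxypentadecyl]-4,5-dihydroxycyclopent-2-en-1-one (target)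
Conditions: TFA/H2O 9:1, 0 °C
Reagents that add atoms: none
Why: Acid-catalysed acetal hydrolysis should release the C4/C5 diol while the acetate survives brief cold aqueous acid, and C5, being quaternary, allows neither enolisation nor β-elimination that could scramble C4 or C5.

**Compound list**

1 | ethynyltrimethylsilane | C#C[Si](C)(C)C | starting material
2 | pentadecanal | CCCCCCCCCCCCCCC=O | starting material
3 | lithium (trimethylsilyl)acetylide | [Li]C#C[Si](C)(C)C | intermediate (not isolated)
4 | rac-1-(trimethylsilyl)heptadec-1-yn-3-ol | CCCCCCCCCCCCCCC(O)C#C[Si](C)(C)C | intermediate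
5 | 1-(trimethylsilyl)heptadec-1-yn-3-one | CCCCCCCCCCCCCCC(=O)C#C[Si](C)(C)C | intermediate
6 | (3S)-1-(trimethylsilyl)heptadec-1-yn-3-ol | CCCCCCCCCCCCCC[C@H](O)C#C[Si](C)(C)C | intermediate
7 | (3S)-heptadec-1-yn-3-ol | CCCCCCCCCCCCCC[C@H](O)C#C | intermediate
8 | (3S)-heptadec-1-yn-3-yl acetate | CCCCCCCCCCCCCC[C@H](OC(C)=O)C#C | intermediate
9 | ethene | C=C | starting material
10 | Co2(CO)6 complex of alkyne 8 (both alkyne carbons bridging the Co–Co bond, three CO on each cobalt) | CCCCCCCCCCCCCC[C@H](OC(C)=O)C12[CH]3[Co]1(=C=O)(=C=O)(=C=O)[Co]23(=C=O)(=C=O)=C=O | intermediate (not isolated)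
11 | 2-[(1S)-1-acetoxypentadecyl]cyclopent-2-en-1-one | CCCCCCCCCCCCCC[C@H](OC(C)=O)C1=CCCC1=O | intermediate
12 | (2R,3S)-2-[(1S)-1-acetoxypentadecyl]-2,3-dihydroxycyclopentan-1-one | CCCCCCCCCCCCCC[C@H](OC(C)=O)[C@@]1(O)C(=O)CC[C@@H]1O | intermediate
13 | (1S)-1-[(3aR,6aS)-2,2-dimethyl-4-oxotetrahydro-3aH-cyclopenta[d][1,3]dioxol-3a-yl]pentadecyl acetate | CCCCCCCCCCCCCC[C@H](OC(C)=O)[C@]12OC(C)(C)O[C@H]1CCC2=O | intermediate
14 | (1S)-1-[(3aR,6aS)-2,2-dimethyl-4-(trimethylsilyloxy)-6,6a-dihydro-3aH-cyclopenta[d][1,3]dioxol-3a-yl]pentadecyl acetate | CCCCCCCCCCCCCC[C@H](OC(C)=O)[C@]12OC(C)(C)O[C@H]1CC=C2O[Si](C)(C)C | intermediate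
15 | (1S)-1-[(3aS,6aS)-2,2-dimethyl-4-oxo-4,6a-dihydro-3aH-cyclopenta[d][1,3]dioxol-3a-yl]pentadecyl acetate | CCCCCCCCCCCCCC[C@H](OC(C)=O)[C@]12OC(C)(C)O[C@H]1C=CC2=O | intermediate
16 | (4S,5R)-5-[(1S)-1-acetoxypentadecyl]-4,5-dihydroxycyclopent-2-en-1-one | CCCCCCCCCCCCCC[C@H](OC(C)=O)[C@@]1(O)C(=O)C=C[C@@H]1O | target

**Count**

Total steps: 11. Longest linear sequence: 11 steps (from pentadecanal 2 to 16).

**Steps most likely to fail**

Step 7. The C6 acetoxy group may discriminate the two alkene faces only weakly, since acyloxy groups steer osmium less firmly than ether oxygens, and osmylation of the electron-poor enone may be slow enough for acetyl migration to the new hydroxyls to begin. The fallback carries O6 as a bulky silyl ether through cycloaddition and osmylation and introduces the acetate only once the diol is locked. It sets out from 7. TBSCl and imidazole in DMF should give (3S)-3-(tert-butyldimethylsilyloxy)heptadec-1-yne F1. Co2(CO)8 in CH2Cl2 converts it into the Co2(CO)6 complex of this alkyne F2 (not isolated), and ethene with NMO as in step 6 should give 2-[(1S)-1-(tert-butyldimethylsilyloxy)pentadecyl]cyclopent-2-en-1-one F3. Catalytic OsO4 with NMO in acetone/water, now directed by a silyl ether that follows the anti rule more strictly, should give the C6-O-silyl analogue of diol 12 F4. 2,2-Dimethoxypropane with PPTS gives the C6-O-silyl analogue of acetonide 13 F5. HF·pyridine in THF/pyridine removes the silyl group without base, which avoids retro-aldol cleavage of C5–C6, and gives the C6 hydroxy acetonide F6. Acetylation with Ac2O, pyridine and DMAP brings the sequence back to the route at 13.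

Step 6. The decarbonylated cobalt complex may take up gaseous ethene too slowly, so that decomplexation and alkyne oligomerisation outrun the cycloaddition. The fallback replaces the gas by vinyl benzoate, a liquid ethene equivalent that can be used in large excess. It sets out from 8, which is complexed with Co2(CO)8 as before and treated with vinyl benzoate and NMO monohydrate in CH2Cl2 at rt. The benzoyloxy group is cleaved reductively in the cobalt manifold, so the reaction should deliver 11 directly and the route is rejoined there; no new compound is made (F0). The silyl ether series described for step 7 would in addition take the allylic acetate out of the cycloaddition if that group proved labile towards the amine formed from NMO.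

Step 11. The aqueous acid needed to open the cis-fused acetonide may trigger migration of the acetyl group from O6 to the freed O4 or O5, or acid-induced degradation of the hydroxy enone. The fallback masks the diol as silyl ethers that are removed by fluoride. It sets out from 12. Excess TESOTf and Et3N in CH2Cl2 silylate O4, O5 and the ketone in one operation to give the tris(triethylsilyl) derivative of 12 (O4 and O5 ethers, C1=C2 enol ether) F7. Pd(OAc)2 in MeCN (Saegusa–Ito oxidation) should give the 4,5-bis(triethylsilyl) ether of the target F8. HF·pyridine in THF at 0 °C removes both silyl groups and arrives at 16.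

**Further compounds**

F1 | step 7 | (3S)-3-(tert-butyldimethylsilyloxy)heptadec-1-yne | CCCCCCCCCCCCCC[C@H](O[Si](C)(C)C(C)(C)C)C#C
F2 | step 7 | Co2(CO)6 complex of F1 (not isolated) | CCCCCCCCCCCCCC[C@H](O[Si](C)(C)C(C)(C)C)C12[CH]3[Co]1(=C=O)(=C=O)(=C=O)[Co]23(=C=O)(=C=O)=C=O
F3 | step 7 | 2-[(1S)-1-(tert-butyldimethylsilyloxy)pentadecyl]cyclopent-2-en-1-one | CCCCCCCCCCCCCC[C@H](O[Si](C)(C)C(C)(C)C)C1=CCCC1=O
F4 | step 7 | (2R,3S)-2-[(1S)-1-(tert-butyldimethylsilyloxy)pentadecyl]-2,3-dihydroxycyclopentan-1-one | CCCCCCCCCCCCCC[C@H](O[Si](C)(C)C(C)(C)C)[C@@]1(O)C(=O)CC[C@@H]1O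
F5 | step 7 | C4/C5 acetonide of F4 (C6-O-silyl analogue of 13) | CCCCCCCCCCCCCC[C@H](O[Si](C)(C)C(C)(C)C)[C@]12OC(C)(C)O[C@H]1CCC2=O
F6 | step 7 | C6 hydroxy acetonide (13 without its acetyl group) | CCCCCCCCCCCCCC[C@H](O)[C@]12OC(C)(C)O[C@H]1CCC2=O
F0 | step 6 | none | none
F7 | step 11 | tris(triethylsilyl) derivative of 12 (O4 and O5 ethers, C1=C2 enol ether) | CCCCCCCCCCCCCC[C@H](OC(C)=O)[C@@]1(O[Si](CC)(CC)CC)C(O[Si](CC)(CC)CC)=CC[C@@H]1O[Si](CC)(CC)CC
F8 | step 11 | 4,5-bis(triethylsilyl) ether of 16 | CCCCCCCCCCCCCC[C@H](OC(C)=O)[C@@]1(O[Si](CC)(CC)CC)C(=O)C=C[C@@H]1O[Si](CC)(CC)CC
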